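No rate constant is given for this two-phase flask, so I replace the constants with one time read from the runs.

| flask | substrate | reagent in the second phase | remark | time | volume of the second phase over the first |
|---|---|---|---|---|---|
| Monday's | 24 mM | 1.2 equiv | run made earlier |  |  |
| Friday's | 98 mM | 1.2 equiv | run made earlier |  |  |
| flask | 49 mM | 1.20 equiv |  | 2.0 min | 2.0 |

| run | time / s | target / % | substrate / % |
|---|---|---|---|
| Monday's | 10.0 | 0 | 100.4 |
| Monday's | 25.0 | 1.1 | 100.0 |
| Monday's | 40.0 | 0 | 100.6 |
| Monday's | 60.0 | 0.6 | 99.6 |
| Monday's | 90.0 | 0.9 | 98.7 |
| Friday's | 20.0 | 0.9 | 100.1 |
| Friday's | 40.0 | 1.4 | 99.0 |
| Friday's | 60.0 | 2.0 | 97.2 |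
| Friday's | 80.0 | 4.3 | 95.9 |
| Friday's | 90.0 | 5.8 | 96.1 |

(scatter of a reading: 0.5 percentage points)

- in the second phase: reagent in the second phase; everything else is in the first
- charges count per volume of the first phase; a concentration in a rate is the amount of a species over the volume of its own phase; every rate counts per litre of the first phase
- the analysis behind the earlier runs scatters by 0.5 percentage points, standard deviation
- candidate steps: reagent in the reaction phase -> decomposed reagent; substrate + reagent in the reaction phase -> target; reagent in the reaction phase <-> reagent in the second phase
- the earlier runs hold the two phases in the same ratio of volumes as the flask asked about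

- theta: doubling the amount of reagent in the second phase, all else as stated
- delta: doubling the transfer coefficient of the reagent in the second phase, all else as stated

* the target standing at 2.0 min, as a percentage of the substrate charged
* the change that raises the amount of target at 2.0 min, in percent of the substrate charged most ("none" if none brings more than 2 percentage points) (theta / delta / none)
* amount of target at 2.0 min, in percent of the substrate charged, after theta

Friday's target rises 3.07 times while the time doubles from 40.0 s to 80.0 s; a straight line gives 2, a square law 4. I read this as an induction period: reagent in the second phase crosses into the reaction phase, and target forms from what has arrived. So I take the square law and pool the last readings of both runs, scaled to the flask's charge: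

my estimate of target in the flask at 90.0 s = 49 mM × (0.9% + 5.8%) / (24 mM + 98 mM) = 2.69%

τ = 90.0 s / √2.69% = 549 s

I call τ the full-turnover time: the time at which the square law puts target at one whole substrate charge of this flask, a scale for the reckoning and not an expected event. On that law, target in this flask at time t, as a fraction of the substrate charged, is (t/τ) squared:

(120 s / 549 s) squared = 4.78%

The weak link is the square law beyond the last reading. If reagent in the reaction phase stopped rising at 90.0 s, target would run on straight at that moment's slope:

2.69% × (2 × 120 s / 90.0 s − 1) = 4.48%

I commit to a value between 4.48% and 4.78%, resting on readings that scatter by 0.5 percentage points.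

The forecast says 4.7% (3.6% to 5.8%), which is lower than my square-law 4.78%. It picks theta, with 9.2% (7% to 11.5%), arguing: “The system is nearly linear in reagent because substrate is barely consumed, so doubling the reservoir doubles target”.

The flask gives 3.87%, inside the forecast's range and less than my lower figure. The best change is theta, worth 3.7 points against 1.7 points for delta, and it gives 7.61%.

    reagent in the reaction phase → decomposed reagent (k = 0.00331 s⁻¹)
    substrate + reagent in the reaction phase → target (k = 0.118 M⁻¹ s⁻¹)
    reagent in the reaction phase ⇌ reagent in the second phase, rate k3*([reagent in the reaction phase] - [reagent in the second phase]/K3) per volume of the first phase (partition coefficient = 3.61, kL = 0.0120 s⁻¹)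

Read back, the flask's 3.87% makes τ 610 s, longer than the 549 s from the runs. For the same flask read at 3.0 min, that τ gives (180 s / 610 s) squared = 8.71%, while this neighbour shows 6.55% of target with 93.5% of the substrate left. Reagent in the reaction phase stands at 3.91 mM at 2.00 min and at 4.00 mM at 3.00 min.

(The readings were generated by integration from invented constants, and the scatter is random.)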